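The retrosynthesis (flavanone numbering throughout) first cuts the six ArO–CH2Ph bonds. In ring C it then adds a C2–C4 bond, moving H from C2 to the C4 oxygen, which gives an isomer of the flavanone, a 1a-phenylcyclopropa[b]benzofuran-6b-ol. After that it cuts C3 (one CH2 unit), O1–C2, C6–CH2, C8–CH2 and the two inner CH2–aryl bonds of the side chain.
In the forward direction the three-ring side chain grows by two Negishi/chlorination cycles. Ring A is bought as 2,4,6-trihydroxydeoxybenzoin, and its one unprotected OH (the later O1) steers the first benzyl group to C8 and leaves C6 for iodination and Negishi union with the chain.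
Rings arise in this order: O1–C2 closes a five-membered coumaranone, CH2 is added across its enol ether bond, the five-membered ring is enlarged to six-membered ring C, and hydrogenolysis ends the route.
The enabling feature is that C2 carries both O1 and the phenyl ring and lies β to C4, so an alkoxy radical on C4 of the cyclopropane breaks the C2–C4 bond. The trialkoxy ring A attached to C4 is the site of one-electron oxidation.
For stereochemistry, the racemic cyclopropanol collapses to one planar C2 radical and a chiral thiol sets 2S by H-atom transfer (stereoconvergent). O1–C8a is never broken, so neither C2 nor the C6/C8 pattern can scramble through a chalcone.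
Key step: step 13

Assumption: the sense of induction of the peptide thiol cannot be predicted with certainty, so the mirror-image series (built from L- or D-amino acids) that gives 2S is used.
Abbreviations: MB = 2-(benzyloxy)benzyl. TB = 2-(benzyloxy)-5-{2-(benzyloxy)-5-[2-(benzyloxy)benzyl]benzyl}benzyl.

Step 1
Reactants: 1 2-(benzyloxy)-5-bromobenzaldehyde
Product: 2 [2-(benzyloxy)-5-bromophenyl]methanol
Conditions: NaBH4, MeOH–THF, 0 °C
Reagents that add atoms: none
Why: Borohydride reduction of an aryl aldehyde leaves the aryl bromide and the benzyl ether untouched and gives the building block that is used twice.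

Step 2
Reactants: 3 2-(benzyloxy)benzyl chloride (MB-Cl); 2 [2-(benzyloxy)-5-bromophenyl]methanol
Product: 5 {2-(benzyloxy)-5-[2-(benzyloxy)benzyl]phenyl}methanol (two-ring alcohol), via benzylzinc chloride 4 (not isolated)
Conditions: Zn dust, LiCl, THF, 25 °C; then 2, Pd(OAc)2 (2 mol %), SPhos (4 mol %), THF, 25 °C
Reagents that add atoms: none
Why: LiCl-promoted zinc insertion into a benzylic chloride followed by Negishi cross-coupling, a pairing known to tolerate free hydroxyl groups, makes the ArCH2–Ar bond exactly para to the ring oxygen because the bromide marks that carbon.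

Step 3
Reactants: 5 two-ring alcohol
Product: 6 1-(benzyloxy)-4-[2-(benzyloxy)benzyl]-2-(chloromethyl)benzene (two-ring chloride)
Conditions: SOCl2, CH2Cl2, 0 °C, used without delay
Reagents that add atoms: thionyl chloride, O=S(Cl)Cl
Why: Chlorodehydroxylation of an electron-rich benzylic alcohol with thionyl chloride is fast at low temperature, where self-alkylation of the product should stay slow.

Step 4
Reactants: 6 two-ring chloride; 2 [2-(benzyloxy)-5-bromophenyl]methanol
Product: 8 three-ring alcohol TB-OH, via two-ring benzylzinc chloride 7 (not isolated)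
Conditions: Zn dust, LiCl, THF, 25 °C; then 2, Pd(OAc)2 (2 mol %), SPhos (4 mol %), THF, 25 °C
Reagents that add atoms: none
Why: This second Negishi cycle is of the same type as step 2 and again places the new CH2–aryl bond para to the ring oxygen.

Step 5
Reactants: 8 three-ring alcohol TB-OH
Product: 9 three-ring chloride TB-Cl
Conditions: SOCl2, CH2Cl2, 0 °C, used without delay
Reagents that add atoms: thionyl chloride, O=S(Cl)Cl
Why: The chlorodehydroxylation is the same as in step 3.

Step 6
Reactants: 10 2-phenyl-1-(2,4,6-trihydroxyphenyl)ethan-1-one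
Product: 11 1-[2,4-bis(benzyloxy)-6-hydroxyphenyl]-2-phenylethan-1-one
Conditions: BnBr (2.1 equiv), K2CO3, acetone, reflux
Reagents that add atoms: benzyl bromide, BrCc1ccccc1
Why: Williamson etherification stops at the diether because the last ortho hydroxyl is tied to the ketone by a strong hydrogen bond, and since the two ortho hydroxyls of 10 are equivalent the one free OH (the later O1) is defined without any regiochemical choice.

Step 7
Reactants: 11 dibenzyl ether ketone; 3 2-(benzyloxy)benzyl chloride
Product: 12 1-[4,6-bis(benzyloxy)-2-hydroxy-3-(MB)phenyl]-2-phenylethan-1-one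
Conditions: ZnCl2 (1 equiv), 1,4-dioxane, 25–40 °C, slow addition of 3 (1.0 equiv)
Reagents that add atoms: none
Why: Zinc chloride-mediated Friedel–Crafts benzylation by the o-alkoxy-stabilised benzylic cation should go to C3, ortho to the free OH and flanked by only one benzyloxy group, rather than to C5 between two benzyloxy groups, which is the preference that halogenation of 2-hydroxy-4,6-dialkoxyaryl ketones shows.

Step 8
Reactants: 12 C3-benzylated ketone
Product: 13 1-[4,6-bis(benzyloxy)-2-hydroxy-5-iodo-3-(MB)phenyl]-2-phenylethan-1-one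
Conditions: NIS (1.0 equiv), MeCN–CH2Cl2, 0 °C, dark
Reagents that add atoms: N-iodosuccinimide, O=C1CCC(=O)N1I
Why: Electrophilic aromatic iodination takes the only free position of the most activated ring, para to the free phenol, under neutral conditions that leave the anisole-like outer rings and the enolisable CH2 alone.

Step 9
Reactants: 9 three-ring chloride TB-Cl; 13 aryl iodide
Product: 15 1-[4,6-bis(benzyloxy)-2-hydroxy-3-(MB)-5-(TB)phenyl]-2-phenylethan-1-one, via three-ring benzylzinc chloride 14 (not isolated)
Conditions: Zn dust, LiCl, THF, 25 °C; then slow addition to 13, Pd(OAc)2 (3 mol %), SPhos (6 mol %), THF, 25–50 °C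
Reagents that add atoms: none
Why: Negishi sp3–sp2 cross-coupling with a bulky biarylphosphine copes with the two ortho benzyloxy groups, and slowly added benzylic zinc reagents are known to couple faster than a phenol protonates them.

Step 10
Reactants: 15 fully substituted deoxybenzoin
Product: 16 racemic 2-bromo-1-[4,6-bis(benzyloxy)-2-hydroxy-3-(MB)-5-(TB)phenyl]-2-phenylethan-1-one
Conditions: CuBr2 (2.2 equiv), EtOAc–CHCl3 1:1, reflux
Reagents that add atoms: copper(II) bromide, Br[Cu]Br
Why: Heterogeneous copper(II) bromide brominates the enol of the aryl benzyl ketone at its doubly activated α-carbon, ring A has no free position left, and the racemic stereocentre formed is erased in step 11.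

Step 11
Reactants: 16 α-bromo ketone
Product: 18 4,6-bis(benzyloxy)-7-(MB)-5-(TB)-2-phenyl-3-(triethylsilyloxy)benzofuran, via coumaranone 17 (not isolated)
Conditions: Et3N (3 equiv), CH2Cl2, 0 °C to rt, argon; then TESOTf (1.3 equiv), 0 °C
Reagents that add atoms: triethylsilyl trifluoromethanesulfonate, CC[Si](CC)(CC)OS(=O)(=O)C(F)(F)F
Why: Intramolecular Williamson etherification (5-exo-tet) by the only free phenol fixes O1 next to the MB-bearing carbon, and soft enolisation with silyl triflate and amine traps the air-sensitive coumaranone on oxygen as the aromatic 3-siloxybenzofuran.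

Step 12
Reactants: 18 3-siloxybenzofuran
Product: 20 racemic cis-fused 4,6-bis(benzyloxy)-3-(MB)-5-(TB)-1a-phenyl-1a,6b-dihydro-1H-cyclopropa[b]benzofuran-6b-ol, via siloxycyclopropane 19 (not isolated)
Conditions: Et2Zn (5 equiv), CH2I2 (10 equiv), CH2Cl2, 0 °C to rt; aqueous work-up; then TBAF, AcOH, THF, 0 °C; purification on deactivated silica
Reagents that add atoms: diiodomethane, ICI
Why: Simmons–Smith cyclopropanation (Furukawa variant) adds CH2 to the silyl enol ether bond, the most electron-rich and least aromatic π bond of the benzofuran, necessarily cis so that one racemic diastereomer forms, and acetic acid-buffered fluoride frees the cyclopropanol without base-induced opening.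

Step 13
Reactants: 20 racemic cyclopropanol
Product: 22 (2S)-5,7-bis(benzyloxy)-8-(MB)-6-(TB)-2-phenylchroman-4-one (hexabenzyl ether of the target), via flavan-2-yl radical 21 (not isolated)
Conditions: [Ir(dF(CF3)ppy)2(5,5'-d(CF3)bpy)]PF6 (2 mol %), 2,4,6-collidine (2 equiv), Boc-Cys-Pro-Aib-Phe-NMe2-type β-turn peptide thiol (10 mol %; Pro of the opposite series to Cys and Phe; whichever enantiomer leads to 2S), CH2Cl2 (0.05 M), blue LED, 0 °C, argon, stopped at full conversion
Reagents that add atoms: none
Why: Proposed new method: the excited Ir(III) complex oxidises the hexasubstituted trialkoxy ring A of racemic 20 (not conjugated to a carbonyl at this stage, hence the most electron-rich arene present), collidine-assisted proton-coupled electron transfer turns the adjacent C4–OH into an alkoxy radical, strain-driven β-scission of the C2–C4 zero bridge merges the furan ring (O1, C2, C4, C4a, C8a) and the cyclopropane into the six-membered pyranone carrying the planar C2 radical 21, this radical takes H from the thiol, and Ir(II) plus collidinium regenerate the thiol, so the step is a redox-neutral isomerisation. The closest known reaction types are the PCET ring-opening isomerisation of aryl-substituted cyclic alcohols with an Ir photocatalyst, a pyridine base and a thiol H donor, the oxidative one-carbon ring expansion of bicyclo[n.1.0]alkan-1-ols and their silyl ethers, and enantioselective H-atom transfer from cysteine-peptide or thiosugar catalysts to prochiral α-heteroatom radicals, and their union on a cyclopropa[b]benzofuranol is new. No ring is closed from a chain: ring C arises by endocyclic bond cleavage of the 2-oxabicyclo[3.1.0]hexane (5 + 3 to 6), and any exocyclic C3–C4 cleavage should be harmless because the primary radical re-adds 3-exo-trig to the ketone and drains to the far more stable radical 21. Both stereocentres of 20 are erased in 21, so both enantiomers converge, and the only new stereocentre, C2, is set by the chiral thiol, which is docked by peptide N–H hydrogen bonds to the new C4=O two atoms away and delivers H to the face that gives 2S. The step needs endocyclic scission (secured by O1 and phenyl on C2), H transfer from the catalyst alone (collidine, solvent and the ArCH2Ar and OCH2Ph groups are poor donors to a stabilised radical) and no later erosion (ring A of 22 is deactivated by the C4 ketone against re-oxidation, and thiyl radicals are removed by Ir(II)). Because O1–C8a is never broken, the C6/C8 pattern fixed in step 11 cannot scramble by a Wessely–Moser type opening.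

Step 14
Reactants: 22 hexabenzyl ether
Product: 23 sarmentosumin B
Conditions: H2 (1 atm), 10 % Pd/C, EtOAc–MeOH 1:1, rt
Reagents that add atoms: none
Why: Catalytic hydrogenolysis cleaves the six primary benzyl aryl ethers under neutral conditions in which the flavanone cannot open to a chalcone, so C2 keeps its configuration, and the diarylmethane carbons and the slower secondary C2–O1 bond should stay intact if the uptake is monitored.

Compound list
1 | 2-(benzyloxy)-5-bromobenzaldehyde | O=Cc1cc(Br)ccc1OCc1ccccc1 | starting material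
2 | [2-(benzyloxy)-5-bromophenyl]methanol | OCc1cc(Br)ccc1OCc1ccccc1 | intermediate
3 | 2-(benzyloxy)benzyl chloride | ClCc1ccccc1OCc1ccccc1 | starting material
4 | 2-(benzyloxy)benzylzinc chloride | Cl[Zn]Cc1ccccc1OCc1ccccc1 | intermediate
5 | {2-(benzyloxy)-5-[2-(benzyloxy)benzyl]phenyl}methanol | OCc1cc(Cc2ccccc2OCc2ccccc2)ccc1OCc1ccccc1 | intermediate
6 | 1-(benzyloxy)-4-[2-(benzyloxy)benzyl]-2-(chloromethyl)benzene | ClCc1cc(Cc2ccccc2OCc2ccccc2)ccc1OCc1ccccc1 | intermediate
7 | two-ring benzylzinc chloride | Cl[Zn]Cc1cc(Cc2ccccc2OCc2ccccc2)ccc1OCc1ccccc1 | intermediate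
8 | three-ring alcohol TB-OH | OCc1cc(Cc2cc(Cc3ccccc3OCc3ccccc3)ccc2OCc2ccccc2)ccc1OCc1ccccc1 | intermediate
9 | three-ring chloride TB-Cl | ClCc1cc(Cc2cc(Cc3ccccc3OCc3ccccc3)ccc2OCc2ccccc2)ccc1OCc1ccccc1 | intermediate
10 | 2-phenyl-1-(2,4,6-trihydroxyphenyl)ethan-1-one | O=C(Cc1ccccc1)c1c(O)cc(O)cc1O | starting material
11 | 1-[2,4-bis(benzyloxy)-6-hydroxyphenyl]-2-phenylethan-1-one | O=C(Cc1ccccc1)c1c(O)cc(OCc2ccccc2)cc1OCc1ccccc1 | intermediate
12 | 1-[4,6-bis(benzyloxy)-2-hydroxy-3-(MB)phenyl]-2-phenylethan-1-one | O=C(Cc1ccccc1)c1c(O)c(Cc2ccccc2OCc2ccccc2)c(OCc2ccccc2)cc1OCc1ccccc1 | intermediate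
13 | 1-[4,6-bis(benzyloxy)-2-hydroxy-5-iodo-3-(MB)phenyl]-2-phenylethan-1-one | O=C(Cc1ccccc1)c1c(O)c(Cc2ccccc2OCc2ccccc2)c(OCc2ccccc2)c(I)c1OCc1ccccc1 | intermediate
14 | three-ring benzylzinc chloride TB-ZnCl | Cl[Zn]Cc1cc(Cc2cc(Cc3ccccc3OCc3ccccc3)ccc2OCc2ccccc2)ccc1OCc1ccccc1 | intermediate
15 | 1-[4,6-bis(benzyloxy)-2-hydroxy-3-(MB)-5-(TB)phenyl]-2-phenylethan-1-one | O=C(Cc1ccccc1)c1c(O)c(Cc2ccccc2OCc2ccccc2)c(OCc2ccccc2)c(Cc2cc(Cc3cc(Cc4ccccc4OCc4ccccc4)ccc3OCc3ccccc3)ccc2OCc2ccccc2)c1OCc1ccccc1 | intermediate
16 | racemic α-bromo ketone of 15 | O=C(C(Br)c1ccccc1)c1c(O)c(Cc2ccccc2OCc2ccccc2)c(OCc2ccccc2)c(Cc2cc(Cc3cc(Cc4ccccc4OCc4ccccc4)ccc3OCc3ccccc3)ccc2OCc2ccccc2)c1OCc1ccccc1 | intermediate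
17 | racemic 4,6-bis(benzyloxy)-7-(MB)-5-(TB)-2-phenylbenzofuran-3(2H)-one | O=C1C(c2ccccc2)Oc2c(Cc3ccccc3OCc3ccccc3)c(OCc3ccccc3)c(Cc3cc(Cc4cc(Cc5ccccc5OCc5ccccc5)ccc4OCc4ccccc4)ccc3OCc3ccccc3)c(OCc3ccccc3)c21 | intermediate
18 | 4,6-bis(benzyloxy)-7-(MB)-5-(TB)-2-phenyl-3-(triethylsilyloxy)benzofuran | CC[Si](CC)(CC)Oc1c(-c2ccccc2)oc2c(Cc3ccccc3OCc3ccccc3)c(OCc3ccccc3)c(Cc3cc(Cc4cc(Cc5ccccc5OCc5ccccc5)ccc4OCc4ccccc4)ccc3OCc3ccccc3)c(OCc3ccccc3)c12 | intermediate
19 | racemic cis-fused 6b-(triethylsilyloxy)cyclopropa[b]benzofuran | CC[Si](CC)(CC)OC12CC1(c1ccccc1)Oc1c(Cc3ccccc3OCc3ccccc3)c(OCc3ccccc3)c(Cc3cc(Cc4cc(Cc5ccccc5OCc5ccccc5)ccc4OCc4ccccc4)ccc3OCc3ccccc3)c(OCc3ccccc3)c12 | intermediate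
20 | racemic cis-fused 1a-phenylcyclopropa[b]benzofuran-6b-ol | OC12CC1(c1ccccc1)Oc1c(Cc3ccccc3OCc3ccccc3)c(OCc3ccccc3)c(Cc3cc(Cc4cc(Cc5ccccc5OCc5ccccc5)ccc4OCc4ccccc4)ccc3OCc3ccccc3)c(OCc3ccccc3)c12 | intermediate
21 | 4-oxoflavan-2-yl radical | O=C1C[C](c2ccccc2)Oc2c(Cc3ccccc3OCc3ccccc3)c(OCc3ccccc3)c(Cc3cc(Cc4cc(Cc5ccccc5OCc5ccccc5)ccc4OCc4ccccc4)ccc3OCc3ccccc3)c(OCc3ccccc3)c21 | intermediate
22 | (2S)-5,7-bis(benzyloxy)-8-(MB)-6-(TB)-2-phenylchroman-4-one | O=C1C[C@@H](c2ccccc2)Oc2c(Cc3ccccc3OCc3ccccc3)c(OCc3ccccc3)c(Cc3cc(Cc4cc(Cc5ccccc5OCc5ccccc5)ccc4OCc4ccccc4)ccc3OCc3ccccc3)c(OCc3ccccc3)c21 | intermediate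
23 | sarmentosumin B | O=C1C[C@@H](c2ccccc2)Oc2c(Cc3ccccc3O)c(O)c(Cc3cc(Cc4cc(Cc5ccccc5O)ccc4O)ccc3O)c(O)c21 | target

Total step count: 14. Longest linear sequence: 11 (steps 1, 2, 3, 4, 5, 9, 10, 11, 12, 13, 14).

Steps most likely to fail

1. Step 13. The risks are poor facial selectivity in the H-atom transfer, slow erosion of the enantiomeric purity by reversible H abstraction at C2, and non-radical background opening of the cyclopropanol. The fallback sets out from 20 and returns at 22.
   - The isomerisation is run in its known achiral form (same Ir catalyst and collidine, thiophenol as H donor) to give the racemic hexabenzyl flavanone F1.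
   - Asymmetric transfer hydrogenation under kinetic-resolution conditions (Cp*Rh–TsDPEN, HCO2H/Et3N, EtOAc, rt), with the catalyst enantiomer that consumes the 2R ketone, turns that half into the cis-(2R,4R)-flavan-4-ol F2.
   - The untouched 2S ketone, separated by chromatography, is 22. The stereocentre then comes from resolution and not from the ring expansion.

2. Step 12. The risks are sluggish carbenoid transfer to the hindered, tetrasubstituted and partly aromatic C2=C3 bond, and zinc iodide-induced desilylation or isomerisation of the siloxycyclopropane. The fallback sets out from 16 and returns at 22.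
   - K2CO3 in DMF under argon closes coumaranone 17, and its enolate is C-alkylated in the same pot with excess CH2I2 to the racemic 2-(iodomethyl) ketone F3.
   - Slow addition of Bu3SnH/AIBN in refluxing benzene (classical Dowd–Beckwith ring expansion, the same 1,2-acyl shift entered from the carbon radical) gives the racemic hexabenzyl flavanone F1.
   - F1 is resolved by the transfer hydrogenation described under step 13 to 22.

3. Step 7. The risks are attack at C5 instead of C3, double benzylation, and self-condensation of the benzylic chloride. The fallback sets out from 11 and returns at 12.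
   - NIS in MeCN iodinates 11 ortho to the free OH to give the 3-iodo ketone F4, whose substitution pattern can be checked before any carbon is attached.
   - Negishi coupling of F4 with benzylzinc chloride 4 under the conditions of step 2 gives 12. The position is then fixed by the halide and not by the selectivity of a cation.

Further compounds
F1 | step 13 | racemic 5,7-bis(benzyloxy)-8-(MB)-6-(TB)-2-phenylchroman-4-one | O=C1CC(c2ccccc2)Oc2c(Cc3ccccc3OCc3ccccc3)c(OCc3ccccc3)c(Cc3cc(Cc4cc(Cc5ccccc5OCc5ccccc5)ccc4OCc4ccccc4)ccc3OCc3ccccc3)c(OCc3ccccc3)c21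
F2 | step 13 | cis-(2R,4R)-5,7-bis(benzyloxy)-8-(MB)-6-(TB)-2-phenylchroman-4-ol | O[C@@H]1C[C@H](c2ccccc2)Oc2c(Cc3ccccc3OCc3ccccc3)c(OCc3ccccc3)c(Cc3cc(Cc4cc(Cc5ccccc5OCc5ccccc5)ccc4OCc4ccccc4)ccc3OCc3ccccc3)c(OCc3ccccc3)c21
F3 | step 12 | racemic 4,6-bis(benzyloxy)-2-(iodomethyl)-7-(MB)-5-(TB)-2-phenylbenzofuran-3(2H)-one | O=C1C(CI)(c2ccccc2)Oc2c(Cc3ccccc3OCc3ccccc3)c(OCc3ccccc3)c(Cc3cc(Cc4cc(Cc5ccccc5OCc5ccccc5)ccc4OCc4ccccc4)ccc3OCc3ccccc3)c(OCc3ccccc3)c21
F4 | step 7 | 1-[4,6-bis(benzyloxy)-2-hydroxy-3-iodophenyl]-2-phenylethan-1-one | O=C(Cc1ccccc1)c1c(O)c(I)c(OCc2ccccc2)cc1OCc1ccccc1
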